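## Analysis of the target

The target is a 7-oxabicyclo[4.1.0]hept-3-en-2-one, a cyclohexenone fused to an oxirane. The ring atoms are numbered C1 (bears the (E)-hept-1-enyl group), C2 (bears CH2OH), C3 (carbinol), C4 and C5 (oxirane carbons, C5 quaternary) and C6 (ketone). The three stereocentres C3, C4 and C5 are contiguous and all S. The C3 hydroxyl and the oxirane oxygen lie on the same ring face, and the C5 side chain lies on the opposite face. The C1=C2 alkene is tetrasubstituted and sits in a cross-conjugated dienone. Two further alkene geometries lie outside the ring: E in the heptenyl group and E in the 2-methylbut-2-enoic acid chain. The epoxy ketone is easily reduced and base-labile, the epoxy alcohol can undergo oxirane migration, and the side chain has a doubly allylic CH2 and a free acid. The difficulty is the density of functionality: six functionalised ring carbons, a quaternary oxirane carbon next to the ketone, and a tetrasubstituted alkene that is hard to complete by coupling on a crowded ring. The strategy rests on one feature: C3 lies between alkene carbon C2 and oxirane carbon C4, so adding an alkenyl metal at C2 to an aldehyde at C3 on a preformed oxirane makes the ring and the carbinol in one step.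

## Retrosynthetic reasoning

**34 back to 31 (functional-group level only).** The acid, the free hydroxyls and the epoxy ketone tolerate the least, so they appear last: desilylation (34 from 33), Pinnick oxidation of an enal (33 from 32), and one double oxidation of diol 31 that makes the C6 ketone and the side-chain enal together (32). C6 stays at the alcohol level until then because the ring-forming step uses a reducing metal. The side chain stays an allylic ether because every earlier organometallic step would attack an ester.

**31 back to 28 (protecting-group relay).** The C3 hydroxyl of 28 is capped (29), then the C6 triethylsilyl ether and the PMB ether are removed in turn (30, 31). Three silyl ethers of graded lability make this possible without touching the oxirane.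

**28 to 25 (cut C2–C3).** This is the ring bond between the alkene carbon C2 and the carbinol carbon C3. Cutting here, and not at C1–C6 or C5–C6, leaves an alkenyl iodide and an aldehyde, a pair that couples under neutral, non-basic conditions in the presence of an oxirane. The tetrasubstituted alkene, the heptenyl group and the oxirane are already in place in 25, so the ring closure forms one σ-bond and one stereocentre. The forward reaction has to close a six-membered ring and place the new hydroxyl cis to the oxirane oxygen.

**25 to 23 via 24 (cut C4–O and C5–O).** The oxirane is taken back to the Z-alkene of allylic alcohol 23. The C3 hydroxyl that later becomes the aldehyde is also the handle for a Sharpless epoxidation, so no extra directing group is needed. The Z geometry of 23 becomes the cis relation of C3 and C6 on the oxirane, which the fused ring requires.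

**23 to 21 via 22 (protecting groups).** C6 must be a silyl ether before C3 is oxidised, otherwise the C6 hydroxyl would add to the aldehyde. Both oxygens are therefore triethylsilylated and the unhindered primary one is freed again.

**21 to 15 and 18 (cut C1–C1' and C2–I).** The heptenyl group and the iodide are added anti across the C1≡C2 triple bond of propargylic alcohol 15, with the C6 alkoxide as directing group. This fixes iodine cis to the C6 arm, which the ring closure requires, and builds the tetrasubstituted alkene on an open chain rather than on the ring.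

**15 to 14, and 14 to 9 and 12 (C6 configuration; cut C5–C6).** C6 ends as a ketone, but it is set as one configuration. It is the only stereocentre present when the oxirane is made and the only one remote from the aldehyde when the ring is closed, so a mixture would make both steps ambiguous. Ynone 14 allows a Corey–Bakshi–Shibata reduction and is assembled by acylating the alkenyllithium from 9 with Weinreb amide 12.

**9 to 6 via 8 (C5–I and C4–H).** The Z-iodoalkene comes from hydroxyl-directed trans-hydroalumination of propargylic alcohol 6, so the C4=C5 geometry is set by a stereospecific reaction.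

**6 to 5 and 1; 5 to 4 to 2 to 1 (side chain).** The skipped enyne is cut between the propargylic CH2 and the alkyne into allylic bromide 5 and propargyl alcohol 1. The E-trisubstituted alkene of 4 comes from syn-methylalumination and hydroxymethylation of alkyne 2, itself the PMB ether of 1.

**12 from 10; 18 from 16.** The Weinreb amide is made from the commercial silyl propargyl ether 10, and the E-iodoalkene from hept-1-yne 16 by syn-hydrometallation.

## Alternatives that were turned down

**Alternative 1:** The C3 oxygen and the oxirane oxygen are traced back to one molecule of dioxygen. The endoperoxide A1 would be isomerised by Co(TPP), the tetraphenylporphyrin complex of divalent cobalt, to the syn-bis-epoxide A2. Oxidation at C6 and base-induced opening of the C2–C3 oxirane would then give the C1=C2 enone and the C3 hydroxyl.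
- For it: the cis relation between the C3 oxygen and the remaining oxirane is built in, because both oxygens come from the same bridge. On this point it is stronger than the chosen route, whose ring closure must select an aldehyde face. Both bridgeheads are fully substituted, so the usual base-induced fragmentation of endoperoxides is blocked.
- Against it: A2 has neither the heptenyl group nor the C1=C2 bond. The tetrasubstituted alkene would have to be completed by halogenation and cross-coupling at the most hindered ring position. The absolute configuration of all three centres would depend on one silyloxy-bearing carbon steering the face of the cycloaddition.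
- Comparison: the chosen route sets C4 and C5 by reagent control and brings the complete, geometrically defined diene into the ring closure.

**Alternative 2:** C4–C5 and C5–O are cut. Base would enolise the α-chloro ketone of A3, the enolate would add to the aldehyde and the alkoxide would displace chloride, giving A4.
- For it: ring, oxirane and quaternary centre form in one operation, and C6 is a ketone from the start. This is better redox and bond economy than the chosen route, and it needs no stoichiometric chromium.
- Against it: the only stereocentre of A3 is C3, which is α to the aldehyde and vinylogous to the C6 ketone. The base that forms the enolate can epimerise it before ring closure. The cis relation of the C3 oxygen and the oxirane rests on acyclic 1,2-induction alone. The prenyl end of A4 must still be oxidised site-selectively to the E-acid in the presence of a diene and other allylic positions.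
- Comparison: the chosen route keeps every set stereocentre under neutral conditions and carries the side chain with its oxygen already in place.

**Alternative 3:** The C1=C2 and C1'=C2' double bonds are cut. Enyne A5 and hept-1-ene A6 would react with second-generation Grubbs catalyst RuCl2(H2IMes)(PCy3)(CHPh) in a tandem ring-closing and cross-metathesis to give A7.
- For it: one catalytic step forms the ring and attaches the chain. It is more convergent and more step-economic at the key step than the chosen route.
- Against it: the ring closure must produce a tetrasubstituted ring alkene from a 1,1-disubstituted alkene flanked by two silyloxy carbons, which is demanding for this catalyst. The order of events (alkene first or alkyne first) decides ring size and diene regiochemistry. The cross-metathesis leg gives no guarantee of E geometry. A5 needs the C3 carbinol and oxirane relation set by an intermolecular addition to an epoxy aldehyde, the same facial problem without a ring to help.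
- Comparison: the chosen route fixes position and geometry of both alkenes by stereospecific reactions before cyclisation and forms only a C–C single bond in the ring-closing event.

Key step: step 16

Assumption: tert-butyldimethyl(prop-2-yn-1-yloxy)silane (10) is bought, and the atoms of all open-chain intermediates carry the ring numbers C1–C6 they end up with.

## Route

Step 1
Reactants: 1 prop-2-yn-1-ol
Product: 2 1-methoxy-4-[(prop-2-yn-1-yloxy)methyl]benzene
Conditions: NaH, 4-methoxybenzyl chloride, Bu4NI (cat.), THF, 0 °C to rt
Reagents that add atoms: 4-methoxybenzyl chloride, COc1ccc(CCl)cc1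
Why: Williamson etherification of the sodium alkoxide; the PMB ether survives the organoaluminium, organolithium and Grignard steps and is removed oxidatively near the end.

Step 2
Reactants: 2 1-methoxy-4-[(prop-2-yn-1-yloxy)methyl]benzene
Product: 4 (E)-4-(4-methoxybenzyloxy)-3-methylbut-2-en-1-ol, via alkenyl(dimethyl)alane 3 (not isolated)
Conditions: AlMe3, Cp2ZrCl2 (0.25 equiv), CH2Cl2, 0 °C to rt; then n-BuLi, THF, −30 °C; (CH2O)n, rt
Reagents that add atoms: trimethylaluminium, C[Al](C)C; paraformaldehyde (as formaldehyde), C=O
Why: Negishi zirconium-catalysed methylalumination adds methyl and aluminium syn across the terminal alkyne with methyl on the inner carbon, and the derived aluminate is hydroxymethylated with retention; the E-trisubstituted alkene of the side chain is therefore set stereospecifically.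

Step 3
Reactants: 4 (E)-4-(4-methoxybenzyloxy)-3-methylbut-2-en-1-ol
Product: 5 1-{[(E)-4-bromo-2-methylbut-2-enyl]oxymethyl}-4-methoxybenzene
Conditions: CBr4, PPh3, CH2Cl2, 0 °C
Reagents that add atoms: carbon tetrabromide, BrC(Br)(Br)Br
Why: Appel bromination of a primary allylic alcohol under neutral conditions; substitution at the primary carbon leaves the alkene geometry untouched.

Step 4
Reactants: 5 1-{[(E)-4-bromo-2-methylbut-2-enyl]oxymethyl}-4-methoxybenzene; 1 prop-2-yn-1-ol
Product: 6 (E)-7-(4-methoxybenzyloxy)-6-methylhept-5-en-2-yn-1-ol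
Conditions: CuI (cat.), NaI, K2CO3, DMF, rt
Reagents that add atoms: none
Why: Copper acetylide alkylation of a terminal alkyne with a primary allylic bromide; attack at the primary end is favoured because the other end would become quaternary, and the free carbinol is kept for the next step.

Step 5
Reactants: 6 (E)-7-(4-methoxybenzyloxy)-6-methylhept-5-en-2-yn-1-ol
Product: 8 (2Z,5E)-3-iodo-7-(4-methoxybenzyloxy)-6-methylhepta-2,5-dien-1-ol, via sodium alkenylaluminate chelate 7 (not isolated)
Conditions: NaAlH2(OCH2CH2OCH3)2, THF, 0 °C to rt; EtOAc; then I2, −78 °C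
Reagents that add atoms: iodine, [I][I]
Why: Hydroxyl-directed trans-hydroalumination of the propargylic alcohol places aluminium on the distal alkyne carbon inside a five-membered aluminate, and iodinolysis with retention gives the Z-iodoalkene with iodine cis to the hydroxymethyl group; this geometry later puts C3 and C6 cis on the oxirane.

Step 6
Reactants: 8 (2Z,5E)-3-iodo-7-(4-methoxybenzyloxy)-6-methylhepta-2,5-dien-1-ol
Product: 9 triethylsilyl ether of 8
Conditions: Et3SiCl, imidazole, CH2Cl2, 0 °C
Reagents that add atoms: chlorotriethylsilane, CC[Si](Cl)(CC)CC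
Why: Silylation of the primary allylic alcohol; a free hydroxyl would quench the alkenyllithium and would later let the Z-hydroxy enone close to a furan.

Step 7
Reactants: 10 tert-butyldimethyl(prop-2-yn-1-yloxy)silane
Product: 12 4-(tert-butyldimethylsilyloxy)-N-methoxy-N-methylbut-2-ynamide, via lithium acetylide 11 (not isolated)
Conditions: n-BuLi, THF, −78 °C; ClC(O)N(OMe)Me, −78 to 0 °C
Reagents that add atoms: N-methoxy-N-methylcarbamoyl chloride, CON(C)C(Cl)=O
Why: Deprotonation of the terminal alkyne and acylation with the carbamoyl chloride gives the alkynyl Weinreb amide, an acyl donor that stops at the ketone stage; its carbonyl carbon becomes C6.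

Step 8
Reactants: 9 triethylsilyl ether of 8; 12 4-(tert-butyldimethylsilyloxy)-N-methoxy-N-methylbut-2-ynamide
Product: 14 Z-enynone (C6 ketone between the C4=C5 alkene and the C1≡C2 alkyne), via alkenyllithium 13 (not isolated)
Conditions: t-BuLi (2.1 equiv), Et2O, −78 °C; then 12, −78 to −40 °C; AcOH, −78 °C
Reagents that add atoms: none
Why: Iodine–lithium exchange goes with retention and the alkenyllithium acylates the Weinreb amide (Weinreb ketone synthesis), forming the C5–C6 bond; ether at −78 °C avoids a 1,4 oxygen-to-carbon silyl shift and the cold acidic quench stops the released amine from adding to the ynone.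

Step 9
Reactants: 14 Z-enynone
Product: 15 (R)-propargylic alcohol (C6 carbinol)
Conditions: (R)-2-methyl-CBS-oxazaborolidine (1.0 equiv), BH3·SMe2, THF, −40 °C; MeOH
Reagents that add atoms: none
Why: Corey–Bakshi–Shibata reduction; the slim alkynyl group acts as the small and the α-branched alkenyl group as the large substituent, so the (R)-catalyst should give the (R)-carbinol, the C6 configuration chosen to support both the epoxidation and the ring closure.

Step 10
Reactants: 16 hept-1-yne
Product: 18 (E)-1-iodohept-1-ene, via alkenylzirconocene chloride 17 (not isolated)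
Conditions: Cp2Zr(H)Cl, THF, rt; then I2, 0 °C
Reagents that add atoms: iodine, [I][I]
Why: Hydrozirconation adds Zr–H syn with the metal at the terminus and iodinolysis goes with retention, giving the E-iodoalkene.

Step 11
Reactants: 15 (R)-propargylic alcohol; 18 (E)-1-iodohept-1-ene
Product: 21 Z-iodo dienol (heptenyl on C1 and iodine on C2 with C6–OH free), via (E)-hept-1-enylmagnesium bromide 19 (not isolated), via alkenylmagnesium alkoxide chelate 20 (not isolated)
Conditions: 18, t-BuLi (2 equiv), Et2O, −78 °C, then MgBr2·OEt2 (gives 19, 3 equiv); 15, EtMgBr (1.0 equiv), THF, 0 °C; combine, THF–toluene, 65 °C; then I2, −78 to 0 °C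
Reagents that add atoms: iodine, [I][I]
Why: Hydroxyl-directed anti-carbomagnesiation of a propargylic alcohol: the magnesium alkoxide delivers the alkenyl group to the proximal alkyne carbon C1 and holds magnesium on C2 in a five-membered chelate, cis to C6; iodinolysis with retention then gives the tetrasubstituted Z-iodo diene with iodine cis to the C6 arm and the E-heptenyl group intact.

Step 12
Reactants: 21 Z-iodo dienol
Product: 22 bis-triethylsilyl ether (C3–O and C6–O)
Conditions: Et3SiOTf, 2,6-lutidine, CH2Cl2, −78 °C
Reagents that add atoms: triethylsilyl triflate, CC[Si](CC)(CC)OS(=O)(=O)C(F)(F)F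
Why: Silyl triflate silylation of the hindered, doubly allylic alcohol under non-acidic conditions; C6 has to be a silyl ether before C3 becomes an aldehyde and through the chromium step.

Step 13
Reactants: 22 bis-triethylsilyl ether
Product: 23 Z-allylic alcohol (C3–OH free and C6–OSiEt3 kept)
Conditions: PPTS (cat.), MeOH–CH2Cl2, −20 °C
Reagents that add atoms: none
Why: Acid-catalysed methanolysis should distinguish the unhindered primary triethylsilyl ether from the hindered secondary one and from the primary tert-butyldimethylsilyl ether, so only the C3 allylic alcohol is freed.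

Step 14
Reactants: 23 Z-allylic alcohol
Product: 24 (2S,3S)-epoxy alcohol
Conditions: Ti(OiPr)4, L-(+)-diethyl tartrate, t-BuOOH, 4 Å MS, CH2Cl2, −25 °C
Reagents that add atoms: tert-butyl hydroperoxide, CC(C)(C)OO
Why: Sharpless asymmetric epoxidation of the only free allylic alcohol, a 3,3-disubstituted one of the nerol type; L-(+)-tartrate gives the (2S)-oxiranylmethanol, and syn addition to the Z-alkene puts C3 and C6 cis on the oxirane. In the conformer fixed by allylic 1,3-strain the attacked face carries the C6 silyloxy group and not the bulky dienyl group, so the C6 centre and the reagent should reinforce each other.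

Step 15
Reactants: 24 (2S,3S)-epoxy alcohol
Product: 25 epoxy aldehyde (Z-iodo diene with C6–OSiEt3)
Conditions: Dess–Martin periodinane, pyridine, CH2Cl2, 0 °C
Reagents that add atoms: none
Why: Buffered periodinane oxidation of the primary epoxy alcohol gives the aldehyde without touching silyl ethers, iodide or oxirane; the aldehyde is used at once.

Step 16
Reactants: 25 epoxy aldehyde
Product: 28 cyclised C3 carbinol (hydroxyl cis to the oxirane oxygen), via alkenylchromium dichloride 26 (not isolated), via chromium alkoxide 27 (not isolated)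
Conditions: CrCl2 (8 equiv), NiCl2 (0.1 equiv), degassed THF–DMF 3:1, 0.005 M, rt, 25 added over 6 h
Reagents that add atoms: none
Why: NiCl2 is reduced by CrCl2 to zerovalent nickel, which inserts into the C2–I bond with retention; transmetallation gives the trivalent alkenylchromium 26, which adds to the aldehyde and leaves the chromium alkoxide 27 (Nozaki–Hiyama–Kishi reaction in its known intramolecular alkenyl iodide–aldehyde form). The six-membered ring closes in the 6-exo-trig mode, which is possible only because the preset Z geometry holds the C–Cr bond cis to the C6 arm. The one new stereocentre, C3, is set by the aldehyde face that is attacked: the C5 side chain and the C6 silyloxy group both lie on the ring face opposite to the oxirane oxygen, so the chromium-bound aldehyde oxygen is expected to take the oxirane face, where the oxirane oxygen can also bind chromium, and the hydroxyl ends cis to the oxirane. The step also needs chemoselectivity: the non-basic organochromium leaves oxirane, silyl ethers, PMB ether and the other alkenes alone, C6 is a silyl ether because an epoxy ketone would be reduced by divalent chromium, and slow addition at high dilution keeps the epoxy aldehyde concentration low and suppresses intermolecular coupling.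

Step 17
Reactants: 28 cyclised C3 carbinol
Product: 29 C3 tert-butyldimethylsilyl ether
Conditions: t-BuMe2SiOTf, 2,6-lutidine, CH2Cl2, −78 °C
Reagents that add atoms: tert-butyldimethylsilyl triflate, CC(C)(C)[Si](C)(C)OS(=O)(=O)C(F)(F)F
Why: Silyl triflate silylation of the secondary allylic alcohol at low temperature with a hindered base leaves the oxirane intact; C3 now carries a group that outlasts the removal of the C6 triethylsilyl and PMB groups.

Step 18
Reactants: 29 C3 tert-butyldimethylsilyl ether
Product: 30 C6 carbinol
Conditions: HF·pyridine, pyridine, THF, 0 °C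
Reagents that add atoms: none
Why: Buffered fluoride cleaves a triethylsilyl ether much faster than the two tert-butyldimethylsilyl ethers, and the non-basic medium avoids oxirane migration to the freed C6 oxygen.

Step 19
Reactants: 30 C6 carbinol
Product: 31 diol (C6–OH and side-chain allylic OH)
Conditions: DDQ, CH2Cl2–pH 7 buffer, 0 °C
Reagents that add atoms: none
Why: Oxidative cleavage of the PMB ether through its benzylic cation and hemiacetal; silyl ethers and oxirane are inert, and any over-oxidation of the freed allylic alcohols would only anticipate the next step.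

Step 20
Reactants: 31 diol
Product: 32 keto enal (C6 ketone and side-chain E-enal)
Conditions: Dess–Martin periodinane (3 equiv), pyridine, CH2Cl2, 0 °C to rt
Reagents that add atoms: none
Why: Periodinane oxidation converts the secondary allylic carbinol at C6 into the enone and the primary allylic alcohol into the enal in one operation under buffered conditions; the C6 stereocentre disappears here.

Step 21
Reactants: 32 keto enal
Product: 33 bis-silylated acid
Conditions: NaClO2, NaH2PO4, 2-methylbut-2-ene, t-BuOH–H2O, 0 °C
Reagents that add atoms: sodium chlorite, [Na+].[O-]Cl=O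
Why: Pinnick oxidation; chlorous acid oxidises the enal to the acid without touching the alkenes, and the alkene scavenger removes hypochlorous acid before it can attack the diene.

Step 22
Reactants: 33 bis-silylated acid
Product: 34 target acid
Conditions: HF·pyridine, THF, 0 °C to rt
Reagents that add atoms: none
Why: Fluoride cleaves both silyl ethers under mildly acidic, non-basic conditions, which the epoxy ketone and the epoxy alcohol should tolerate.

## Compound list

1 | prop-2-yn-1-ol | C#CCO | starting material
2 | 1-methoxy-4-[(prop-2-yn-1-yloxy)methyl]benzene | C#CCOCc1ccc(OC)cc1 | intermediate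
3 | dimethyl[(E)-3-(4-methoxybenzyloxy)-2-methylprop-1-enyl]alane (Al and methyl cis) | C[Al](C)/C=C(\C)COCc1ccc(OC)cc1 | intermediate
4 | (E)-4-(4-methoxybenzyloxy)-3-methylbut-2-en-1-ol | OC/C=C(\C)COCc1ccc(OC)cc1 | intermediate
5 | 1-{[(E)-4-bromo-2-methylbut-2-enyl]oxymethyl}-4-methoxybenzene | BrC/C=C(\C)COCc1ccc(OC)cc1 | intermediate
6 | (E)-7-(4-methoxybenzyloxy)-6-methylhept-5-en-2-yn-1-ol | OCC#CC/C=C(\C)COCc1ccc(OC)cc1 | intermediate
7 | sodium aluminate chelate of 6 (five-membered Al–O–CH2–CH=C ring, Al on the alkene carbon that bears the side chain, two 2-methoxyethoxy groups on Al) | [Na+].COCCO[Al-]1(OCCOC)OCC=C1C/C=C(\C)COCc2ccc(OC)cc2 | intermediate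
8 | (2Z,5E)-3-iodo-7-(4-methoxybenzyloxy)-6-methylhepta-2,5-dien-1-ol | OC/C=C(\I)C/C=C(\C)COCc1ccc(OC)cc1 | intermediate
9 | triethyl{[(2Z,5E)-3-iodo-7-(4-methoxybenzyloxy)-6-methylhepta-2,5-dienyl]oxy}silane | CC[Si](CC)(CC)OC/C=C(\I)C/C=C(\C)COCc1ccc(OC)cc1 | intermediate
10 | tert-butyldimethyl(prop-2-yn-1-yloxy)silane | C#CCO[Si](C)(C)C(C)(C)C | starting material
11 | lithium acetylide of 10 | [Li]C#CCO[Si](C)(C)C(C)(C)C | intermediate
12 | 4-(tert-butyldimethylsilyloxy)-N-methoxy-N-methylbut-2-ynamide | CON(C)C(=O)C#CCO[Si](C)(C)C(C)(C)C | intermediate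
13 | alkenyllithium from 9 (Li in place of I, Z geometry kept) | CC[Si](CC)(CC)OC/C=C(\[Li])C/C=C(\C)COCc1ccc(OC)cc1 | intermediate
14 | (7E)-1-(tert-butyldimethylsilyloxy)-9-(4-methoxybenzyloxy)-8-methyl-5-[(Z)-2-(triethylsilyloxy)ethylidene]non-7-en-2-yn-4-one | CC[Si](CC)(CC)OC/C=C(\C(=O)C#CCO[Si](C)(C)C(C)(C)C)C/C=C(\C)COCc1ccc(OC)cc1 | intermediate
15 | (4R,7E)-1-(tert-butyldimethylsilyloxy)-9-(4-methoxybenzyloxy)-8-methyl-5-[(Z)-2-(triethylsilyloxy)ethylidene]non-7-en-2-yn-4-ol | CC[Si](CC)(CC)OC/C=C(\[C@@H](O)C#CCO[Si](C)(C)C(C)(C)C)C/C=C(\C)COCc1ccc(OC)cc1 | intermediate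
16 | hept-1-yne | C#CCCCCC | starting material
17 | chlorobis(cyclopentadienyl)[(E)-hept-1-enyl]zirconium | CCCCC/C=C/[Zr](Cl)(C1C=CC=C1)C1C=CC=C1 | intermediate
18 | (E)-1-iodohept-1-ene | CCCCC/C=C/I | intermediate
19 | (E)-hept-1-enylmagnesium bromide | CCCCC/C=C/[Mg]Br | intermediate
20 | magnesium chelate from 15 and 19 (2,5-dihydro-1,2-oxamagnesole ring, O on C6, Mg on C2, heptenyl on C1) | CC[Si](CC)(CC)OC/C=C(\[C@H]1O[Mg]C(CO[Si](C)(C)C(C)(C)C)=C1/C=C/CCCCC)C/C=C(\C)COCc2ccc(OC)cc2 | intermediate
21 | (2Z,4R,7E)-1-(tert-butyldimethylsilyloxy)-3-[(E)-hept-1-enyl]-2-iodo-9-(4-methoxybenzyloxy)-8-methyl-5-[(Z)-2-(triethylsilyloxy)ethylidene]nona-2,7-dien-4-ol | CC[Si](CC)(CC)OC/C=C(\[C@@H](O)C(/C=C/CCCCC)=C(\I)CO[Si](C)(C)C(C)(C)C)C/C=C(\C)COCc1ccc(OC)cc1 | intermediate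
22 | 4-O-triethylsilyl ether of 21 (4R) | CC[Si](CC)(CC)OC/C=C(\[C@@H](O[Si](CC)(CC)CC)C(/C=C/CCCCC)=C(\I)CO[Si](C)(C)C(C)(C)C)C/C=C(\C)COCc1ccc(OC)cc1 | intermediate
23 | (2Z,5E)-3-[(1R,2Z)-4-(tert-butyldimethylsilyloxy)-2-[(E)-hept-1-enyl]-3-iodo-1-(triethylsilyloxy)but-2-enyl]-7-(4-methoxybenzyloxy)-6-methylhepta-2,5-dien-1-ol | OC/C=C(\[C@@H](O[Si](CC)(CC)CC)C(/C=C/CCCCC)=C(\I)CO[Si](C)(C)C(C)(C)C)C/C=C(\C)COCc1ccc(OC)cc1 | intermediate
24 | {(2S,3S)-3-[(1S,2Z)-4-(tert-butyldimethylsilyloxy)-2-[(E)-hept-1-enyl]-3-iodo-1-(triethylsilyloxy)but-2-enyl]-3-[(E)-4-(4-methoxybenzyloxy)-3-methylbut-2-enyl]oxiran-2-yl}methanol | OC[C@@H]1O[C@]1(C/C=C(\C)COCc2ccc(OC)cc2)[C@@H](O[Si](CC)(CC)CC)C(/C=C/CCCCC)=C(\I)CO[Si](C)(C)C(C)(C)C | intermediate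
25 | (2R,3S)-3-[(1S,2Z)-4-(tert-butyldimethylsilyloxy)-2-[(E)-hept-1-enyl]-3-iodo-1-(triethylsilyloxy)but-2-enyl]-3-[(E)-4-(4-methoxybenzyloxy)-3-methylbut-2-enyl]oxirane-2-carbaldehyde | O=C[C@@H]1O[C@]1(C/C=C(\C)COCc2ccc(OC)cc2)[C@@H](O[Si](CC)(CC)CC)C(/C=C/CCCCC)=C(\I)CO[Si](C)(C)C(C)(C)C | intermediate
26 | alkenylchromium dichloride from 25 (trivalent chromium on C2 in place of iodine) | O=C[C@@H]1O[C@]1(C/C=C(\C)COCc2ccc(OC)cc2)[C@@H](O[Si](CC)(CC)CC)C(/C=C/CCCCC)=C(\[Cr](Cl)Cl)CO[Si](C)(C)C(C)(C)C | intermediate
27 | chromium alkoxide of 28 (O–CrCl2 on C3) | CCCCC/C=C/C1=C(CO[Si](C)(C)C(C)(C)C)[C@H](O[Cr](Cl)Cl)[C@@H]2O[C@]2(C/C=C(\C)COCc3ccc(OC)cc3)[C@H]1O[Si](CC)(CC)CC | intermediate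
28 | (1S,2S,5S,6S)-4-[(tert-butyldimethylsilyloxy)methyl]-3-[(E)-hept-1-enyl]-1-[(E)-4-(4-methoxybenzyloxy)-3-methylbut-2-enyl]-2-(triethylsilyloxy)-7-oxabicyclo[4.1.0]hept-3-en-5-ol | CCCCC/C=C/C1=C(CO[Si](C)(C)C(C)(C)C)[C@H](O)[C@@H]2O[C@]2(C/C=C(\C)COCc3ccc(OC)cc3)[C@H]1O[Si](CC)(CC)CC | intermediate
29 | 5-O-tert-butyldimethylsilyl ether of 28 (1S,2S,5S,6S) | CCCCC/C=C/C1=C(CO[Si](C)(C)C(C)(C)C)[C@H](O[Si](C)(C)C(C)(C)C)[C@@H]2O[C@]2(C/C=C(\C)COCc3ccc(OC)cc3)[C@H]1O[Si](CC)(CC)CC | intermediate
30 | (1R,2S,5S,6S)-5-(tert-butyldimethylsilyloxy)-4-[(tert-butyldimethylsilyloxy)methyl]-3-[(E)-hept-1-enyl]-1-[(E)-4-(4-methoxybenzyloxy)-3-methylbut-2-enyl]-7-oxabicyclo[4.1.0]hept-3-en-2-ol | CCCCC/C=C/C1=C(CO[Si](C)(C)C(C)(C)C)[C@H](O[Si](C)(C)C(C)(C)C)[C@@H]2O[C@]2(C/C=C(\C)COCc3ccc(OC)cc3)[C@H]1O | intermediate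
31 | (1R,2S,5S,6S)-5-(tert-butyldimethylsilyloxy)-4-[(tert-butyldimethylsilyloxy)methyl]-3-[(E)-hept-1-enyl]-1-[(E)-4-hydroxy-3-methylbut-2-enyl]-7-oxabicyclo[4.1.0]hept-3-en-2-ol | CCCCC/C=C/C1=C(CO[Si](C)(C)C(C)(C)C)[C@H](O[Si](C)(C)C(C)(C)C)[C@@H]2O[C@]2(C/C=C(\C)CO)[C@H]1O | intermediate
32 | (E)-4-[(1S,5S,6S)-5-(tert-butyldimethylsilyloxy)-4-[(tert-butyldimethylsilyloxy)methyl]-3-[(E)-hept-1-enyl]-2-oxo-7-oxabicyclo[4.1.0]hept-3-en-1-yl]-2-methylbut-2-enal | CCCCC/C=C/C1=C(CO[Si](C)(C)C(C)(C)C)[C@H](O[Si](C)(C)C(C)(C)C)[C@@H]2O[C@]2(C/C=C(\C)C=O)C1=O | intermediate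
33 | (E)-4-[(1S,5S,6S)-5-(tert-butyldimethylsilyloxy)-4-[(tert-butyldimethylsilyloxy)methyl]-3-[(E)-hept-1-enyl]-2-oxo-7-oxabicyclo[4.1.0]hept-3-en-1-yl]-2-methylbut-2-enoic acid | CCCCC/C=C/C1=C(CO[Si](C)(C)C(C)(C)C)[C@H](O[Si](C)(C)C(C)(C)C)[C@@H]2O[C@]2(C/C=C(\C)C(=O)O)C1=O | intermediate
34 | (E)-4-[(1S,5S,6S)-3-[(E)-hept-1-enyl]-5-hydroxy-4-(hydroxymethyl)-2-oxo-7-oxabicyclo[4.1.0]hept-3-en-1-yl]-2-methylbut-2-enoic acid | CCCCC/C=C/C1=C(CO)[C@H](O)[C@@H]2O[C@]2(C/C=C(\C)C(=O)O)C1=O | target

## Step count and least certain steps

Total: 22 steps. Longest linear sequence: 20 steps (steps 1–6, 8, 9 and 11–22; steps 7 and 10 are side branches).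

**Step 16 (key step).** The most likely failure is poor facial selectivity at the aldehyde. An arrangement with the carbonyl oxygen turned away from the oxirane oxygen (dipoles opposed) would give the hydroxyl trans to the oxirane, and the steric and chelation arguments for the cis product are not compelling. A second failure is reductive opening of the epoxy aldehyde by divalent chromium before the carbon–carbon bond forms. The fallback sets out from 25 and returns at 28. The ring closure is accepted with whatever face it prefers, giving the C3-epimeric carbinol F1 alone or mixed with 28. Dess–Martin oxidation converts the material to the epoxy enone F2. Reduction with NaBH4 and CeCl3·7H2O in methanol at −78 °C should deliver hydride anti to the oxirane oxygen and give 28. The C3 configuration is then set by a small nucleophile on a rigid ring, not by the cyclisation.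

**Step 11.** The most likely failure is slow addition of the 2-substituted alkenyl Grignard reagent to the hindered secondary alkoxide. Long heating would allow loss of silyloxide from the alkenylmagnesium (allene formation) and partial E/Z scrambling of the reagent. The fallback sets out from 15 and returns at 21. Vinylmagnesium chloride (CH2=CHMgCl), the best-behaved reagent in this reaction class, is added in the same hydroxyl-directed anti mode at lower temperature, and iodinolysis gives the vinyl-substituted iodo trienol F3. Cross-metathesis of its terminal vinyl group with hept-1-ene, using second-generation Grubbs catalyst RuCl2(H2IMes)(PCy3)(CHPh), then builds the E-heptenyl group and gives 21. The tetrasubstituted iodoalkene and the trisubstituted alkenes are too hindered to take part.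

**Step 14.** The most likely failure is a slow epoxidation with eroded facial selectivity. The titanium–tartrate catalyst has to accommodate a branched, stereogenic substituent cis to the carbinol. If the C6 centre opposes the tartrate instead of supporting it, reagent control will not override it. The fallback changes the stereochemical pairing and not the reagent. It sets out from 14 and returns at 32, where C6 becomes a ketone. Reduction of 14 with the (S)-oxazaborolidine gives the C6-epimeric propargylic alcohol F4. The conditions of steps 11 to 13 convert it into the iodo dienol F5, the bis-silyl ether F6 and the allylic alcohol F7. Epoxidation with the same L-(+)-tartrate system, now in the other pairing, gives the epoxy alcohol F8. Oxidation gives the epoxy aldehyde F9, ring closure the cyclised carbinol F10, and silylation the silyl ether F11. Removal of the triethylsilyl group gives the C6 carbinol F12 and removal of the PMB group the diol F13. The double oxidation of step 20 converts F13 into 32.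

## Further compounds

F1 | step 16 | C3 epimer of 28 (hydroxyl trans to the oxirane oxygen) | CCCCC/C=C/C1=C(CO[Si](C)(C)C(C)(C)C)[C@@H](O)[C@@H]2O[C@]2(C/C=C(\C)COCc3ccc(OC)cc3)[C@H]1O[Si](CC)(CC)CC
F2 | step 16 | epoxy enone (C3 ketone) from F1 | CCCCC/C=C/C1=C(CO[Si](C)(C)C(C)(C)C)C(=O)[C@@H]2O[C@]2(C/C=C(\C)COCc3ccc(OC)cc3)[C@H]1O[Si](CC)(CC)CC
F3 | step 11 | vinyl analogue of 21 (vinyl on C1 in place of heptenyl) | CC[Si](CC)(CC)OC/C=C(\[C@@H](O)C(/C=C)=C(\I)CO[Si](C)(C)C(C)(C)C)C/C=C(\C)COCc1ccc(OC)cc1
F4 | step 14 | C6 epimer of 15 | CC[Si](CC)(CC)OC/C=C(\[C@H](O)C#CCO[Si](C)(C)C(C)(C)C)C/C=C(\C)COCc1ccc(OC)cc1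
F5 | step 14 | C6 epimer of 21 | CC[Si](CC)(CC)OC/C=C(\[C@H](O)C(/C=C/CCCCC)=C(\I)CO[Si](C)(C)C(C)(C)C)C/C=C(\C)COCc1ccc(OC)cc1
F6 | step 14 | C6 epimer of 22 | CC[Si](CC)(CC)OC/C=C(\[C@H](O[Si](CC)(CC)CC)C(/C=C/CCCCC)=C(\I)CO[Si](C)(C)C(C)(C)C)C/C=C(\C)COCc1ccc(OC)cc1
F7 | step 14 | C6 epimer of 23 | OC/C=C(\[C@H](O[Si](CC)(CC)CC)C(/C=C/CCCCC)=C(\I)CO[Si](C)(C)C(C)(C)C)C/C=C(\C)COCc1ccc(OC)cc1
F8 | step 14 | C6 epimer of 24 | OC[C@@H]1O[C@]1(C/C=C(\C)COCc2ccc(OC)cc2)[C@H](O[Si](CC)(CC)CC)C(/C=C/CCCCC)=C(\I)CO[Si](C)(C)C(C)(C)C
F9 | step 14 | C6 epimer of 25 | O=C[C@@H]1O[C@]1(C/C=C(\C)COCc2ccc(OC)cc2)[C@H](O[Si](CC)(CC)CC)C(/C=C/CCCCC)=C(\I)CO[Si](C)(C)C(C)(C)C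
F10 | step 14 | C6 epimer of 28 | CCCCC/C=C/C1=C(CO[Si](C)(C)C(C)(C)C)[C@H](O)[C@@H]2O[C@]2(C/C=C(\C)COCc3ccc(OC)cc3)[C@@H]1O[Si](CC)(CC)CC
F11 | step 14 | C6 epimer of 29 | CCCCC/C=C/C1=C(CO[Si](C)(C)C(C)(C)C)[C@H](O[Si](C)(C)C(C)(C)C)[C@@H]2O[C@]2(C/C=C(\C)COCc3ccc(OC)cc3)[C@@H]1O[Si](CC)(CC)CC
F12 | step 14 | C6 epimer of 30 | CCCCC/C=C/C1=C(CO[Si](C)(C)C(C)(C)C)[C@H](O[Si](C)(C)C(C)(C)C)[C@@H]2O[C@]2(C/C=C(\C)COCc3ccc(OC)cc3)[C@@H]1O
F13 | step 14 | C6 epimer of 31 | CCCCC/C=C/C1=C(CO[Si](C)(C)C(C)(C)C)[C@H](O[Si](C)(C)C(C)(C)C)[C@@H]2O[C@]2(C/C=C(\C)CO)[C@@H]1O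
A1 | alternative 1 | endoperoxide (2,3-dioxabicyclo[2.2.2]oct-5-ene, silyloxymethyl and ester side chain on the bridgeheads, triethylsilyloxy on the carbon bridge) | C1[C@]2(CO[Si](C)(C)C(C)(C)C)OO[C@@](C/C=C(\C)C(=O)OCC[Si](C)(C)C)(C=C2)[C@H]1O[Si](CC)(CC)CC
A2 | alternative 1 | syn-bis-epoxide (C2–C3 and C4–C5 oxiranes on the same face) | C1[C@]2(CO[Si](C)(C)C(C)(C)C)O[C@@H]2[C@@H]3O[C@]3(C/C=C(\C)C(=O)OCC[Si](C)(C)C)[C@H]1O[Si](CC)(CC)CC
A3 | alternative 2 | α-chloro ketone aldehyde (C5 chloride, C6 ketone, aldehyde carbon that becomes C4) | O=C[C@@H](O[Si](C)(C)C(C)(C)C)/C(CO[Si](C)(C)C(C)(C)C)=C(/C=C/CCCCC)C(=O)C(Cl)CC=C(C)C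
A4 | alternative 2 | bis-silylated epoxy cyclohexenone with prenyl group | CCCCC/C=C/C1=C(CO[Si](C)(C)C(C)(C)C)[C@H](O[Si](C)(C)C(C)(C)C)[C@@H]2O[C@]2(CC=C(C)C)C1=O
A5 | alternative 3 | epoxy enyne (C6 propargylic alcohol with terminal alkyne, 1,1-disubstituted alkene at C2) | C#CC(O)[C@@]1(C/C=C(\C)C(=O)OCC[Si](C)(C)C)O[C@H]1[C@@H](O[Si](C)(C)C(C)(C)C)C(=C)CO[Si](C)(C)C(C)(C)C
A6 | alternative 3 | hept-1-ene | C=CCCCCC
A7 | alternative 3 | C6 carbinol of the protected target skeleton | CCCCC/C=C/C1=C(CO[Si](C)(C)C(C)(C)C)[C@H](O[Si](C)(C)C(C)(C)C)[C@@H]2O[C@]2(C/C=C(\C)C(=O)OCC[Si](C)(C)C)C1O
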